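Start with the clock.

the same everywhere: catalyst 0.39 mol%
- dusk: starting material 0.10 M; coupling partner 1.05 equiv; second substrate 1.5 equiv; run made earlier
- summer: starting material 0.20 M; coupling partner 1.05 equiv; second substrate 1 equiv; run made earlier
- north-east: starting material 0.10 M; coupling partner 1.10 equiv; second substrate 1.00 equiv; time 2.0 min
- south-east: starting material 0.10 M; coupling partner 1.60 equiv; second substrate 1.00 equiv; time 2.0 min

| run | time / s | target / % | isomer of the product / % | starting material / % | over-reaction product / % |
|---|---|---|---|---|---|
| dusk | 20.0 | 20.9 | 1.7 | 78.0 | 1.7 |
| dusk | 40.0 | 26.2 | 4.8 | 70.5 | 3.5 |
| dusk | 50.0 | 25.0 | 2.4 | 70.2 | 3.9 |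
| dusk | 80.0 | 24.1 | 6.0 | 63.4 | 6.4 |
| summer | 10.0 | 31.8 | 1.3 | 67.1 | 0.3 |
| summer | 12.0 | 34.4 | 1.5 | 64.2 | 0.8 |
| summer | 30.0 | 39.8 | 3.0 | 53.8 | 2.7 |
| summer | 80.0 | 30.8 | 10.2 | 50.6 | 11.6 |

(each reading ± 1 percentage point)

- the earlier runs were read with a standard deviation of 1 percentage point

1. which of these there is most of at the end, counted by the starting material in it, north-east (target / isomer of the product / over-reaction product / starting material)
2. which of these there is most of at the end, counted by the starting material in it, south-east (target / isomer of the product / over-reaction product / starting material)
3. amount of the one of these that there is most of at the end, in percent of the starting material charged, north-east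
4. amount of the one of these that there is most of at the end, in percent of the starting material charged, south-east

Suppose starting material is lost in step with the concentrations of catalyst and coupling partner. Both are charged in proportion to it, so the percent clock runs with the square of the charge. My carried quantity is the summer-equivalent time, the time in the flask multiplied by the square of its starting concentration over summer's: 30.0 s for north-east. The readings support this: dusk at 40.0 s matches summer at 10.0 s, with 70.5% against 67.1%, while dusk at 20.0 s still holds 78.0%. So I expect north-east near summer's 53.8%.

Summer stalled after using 47.0% of its coupling partner on starting material, so I let second substrate take an equal amount. Scaling summer's exponent by mean coupling partner, replacing the curve by its mean, with south-east's mean taken from its own consumption and found by repeated substitution, gives south-east 36.1% starting material.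

The second time is the drain time of target, 110 s, read from summer's late readings and taken as first-order, so the clock leaves it unchanged. Held against 2.0 min, it leaves south-east 41.3% target, more than starting material.

The forecast, which held that the stall “suggests the catalyst is dying”, gave starting material at 71% for north-east and starting material at 60% for south-east.

North-east ends with starting material on top at 52.0%; south-east ends with target on top at 38.4%, above starting material at 33.2%.

    target ⇌ isomer of the product (K = 1.10, k = 0.00380 s⁻¹)
    second substrate + coupling partner + catalyst → catalyst + second product (k = 540 M⁻² s⁻¹)
    target → over-reaction product (k = 0.00330 s⁻¹)
    starting material + coupling partner + catalyst → catalyst + target (k = 440 M⁻² s⁻¹)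

Now take south-east at 0.025 M, with the same equivalents and time. Its clock reads 1.88 s. Summer's exponent per second up to its first reading, scaled by mean coupling partner, gives 86.3% starting material. The flask holds 83.5% starting material and 11.1% target.

All runs are simulated with constants of no real substance; noise was put on by code.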